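**Plan**

1. Retrosynthetic cuts, in order: the acetyl–O1′ bond; the C5–O and C1′–O bonds together (syn-dihydroxylation); the exocyclic C5=C1′ bond (aldol condensation), which leaves (R)-4-silyloxycyclopentenone 1 and pentadecanal 2.
2. Forward: the five-membered ring is bought intact and no ring is built; the C15 chain is joined to C5 in steps 1–2, the two oxygens are added in step 4 and the acetate in step 7.
3. Enabling feature (ring: C1 ketone, C2=C3, C4 carbinol, C5 quaternary carbinol; C1′ acetoxy carbon): O5 and O1′ on the adjacent carbons C5/C1′ have the relationship left by syn addition to an (E)-C5=C1′ alkene, and the 4-OH of the cyclopentenone ring is cis to 5-OH, so it can guide OsO4·TMEDA by hydrogen bonding.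
4. Stereochemistry: C4 comes from commercial 1 and is never touched; C5 from delivery of the oxidant on the 4-OH face; C1′ from suprafacial addition to the E alkene.
5. The osmate ester formed in step 4 is kept as a mask for O5/O1′ while O4 is silylated, which allows the acetate to be placed on O1′ alone.

Key step: step 4

Remark: the locants C1–C5 and C1′ defined in line 3 are used for every intermediate. The CIP letter at C5 switches between S and R along the route only because the ranking of C4 against C1′ changes with the O-substituents; the spatial arrangement is that of the target throughout. The N→Os bonds of the osmate esters are written with formal charges in the SMILES.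

**Route**

Step 1
Reactants: 1 (R)-4-(tert-butyldimethylsilyloxy)cyclopent-2-en-1-one; 2 pentadecanal
Product: 4 (4S,5R)-4-(tert-butyldimethylsilyloxy)-5-(1-hydroxypentadecyl)cyclopent-2-en-1-one (4,5-trans; both C1′ epimers), via lithium dienolate 3 (not isolated)
Conditions: LiN(iPr)2 (commercial solution), THF, −78 °C; then 2, −78 °C; AcOH quench at −78 °C
Reagents that add atoms: none
Why: Kinetic deprotonation at C5 and immediate lithium-enolate aldol addition to the unhindered aldehyde, anti to the silyloxy group, should outrun β-elimination of silanolate at −78 °C; the configurations created at C5 and C1′ are erased in step 2, so C4 remains the only centre that matters.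

Step 2
Reactants: 4
Product: 6 (4S,5E)-4-(tert-butyldimethylsilyloxy)-5-pentadecylidenecyclopent-2-en-1-one, via C1′ mesylate 5 (not isolated)
Conditions: MsCl, Et3N (excess), CH2Cl2, 0 °C → rt
Reagents that add atoms: none
Why: Mesylation followed by E1cB elimination (the dehydration half of an aldol condensation) expels mesylate, a far better leaving group than the C4 silanolate, and the enolate pathway funnels both C1′ epimers to the thermodynamically preferred E alkylidene ketone, whose chain points away from the carbonyl oxygen; any minor Z isomer is removed by chromatography.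

Step 3
Reactants: 6
Product: 7 (4S,5E)-4-hydroxy-5-pentadecylidenecyclopent-2-en-1-one
Conditions: 48% aq. HF, MeCN, 0 °C → rt
Reagents that add atoms: none
Why: Acidic fluoride desilylation cleaves the Si–O bond without forming an alkoxide or enolate, so the base-sensitive cross-conjugated dienone and the C4 centre are left untouched and the hydrogen-bond donor needed in step 4 is exposed.

Step 4
Reactants: 7
Product: 8 TMEDA-chelated O5/O1′ osmate ester (dioxo glycolate of hexavalent osmium) of (4S,5S)-4,5-dihydroxy-5-[(1S)-1-hydroxypentadecyl]cyclopent-2-en-1-one, 4-OH free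
Conditions: OsO4 (1.0 equiv), TMEDA (1.1 equiv), CH2Cl2, −78 °C
Reagents that add atoms: osmium tetroxide O=[Os](=O)(=O)=O; N,N,N′,N′-tetramethylethylenediamine CN(C)CCN(C)C
Why: OsO4 bound to TMEDA adds to C5=C1′ of 7 in a concerted, suprafacial (3+2) cycloaddition and the adduct persists as the diamine-chelated glycolate of hexavalent osmium, so both C–O bonds form at once and no carbocycle closes (only the O5–Os–O1′ chelate ring, by that cycloaddition). The closest known reaction type is the hydrogen-bond-directed dihydroxylation of cyclic allylic alcohols with OsO4·TMEDA, in which the diamine makes the oxo ligands good hydrogen-bond acceptors. C5 is controlled by the 4-OH, which hydrogen-bonds to an oxo ligand and draws the reagent to its own ring face, placing O5 cis to O4. C1′ is controlled by the E geometry of the alkene: syn addition on that face to an alkene whose chain is cis to C4 can only give the 1′S centre. The step needs face selectivity and site selectivity over C2=C3; the free allylic hydroxyl secures the first, and the second rests on the exocyclic alkene being trisubstituted with an alkyl donor on C1′ while the ring alkene is a disubstituted enone bond next to the electron-withdrawing carbinol carbon, with one equivalent of oxidant at −78 °C guarding against double osmylation.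

Step 5
Reactants: 8
Product: 9 4-O-tert-butyldiphenylsilyl ether of osmate ester 8
Conditions: TBDPSCl, imidazole, 4-(dimethylamino)pyridine (cat.), DMF, rt
Reagents that add atoms: tert-butyl(chloro)diphenylsilane CC(C)(C)[Si](Cl)(c1ccccc1)c1ccccc1
Why: Imidazole-promoted silylation of the only free hydroxyl; the diamine-chelated glycolate of hexavalent osmium is coordinatively saturated and is known to tolerate silylating and acylating agents, so O5 and O1′ stay masked while O4 receives a group that resists the acid used next.

Step 6
Reactants: 9
Product: 10 (4S,5S)-4-(tert-butyldiphenylsilyloxy)-5-hydroxy-5-[(1S)-1-hydroxypentadecyl]cyclopent-2-en-1-one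
Conditions: conc. HCl (about 5 equiv), MeOH, 0 °C → rt
Reagents that add atoms: none
Why: Acidic methanolysis of the osmate ester: protonation of the diamine opens the chelate and the glycolate is solvolysed from osmium, while the tert-butyldiphenylsilyl ether (stable to dilute methanolic HCl at room temperature) and the enone should not be affected; no stereocentre is involved.

Step 7
Reactants: 10
Product: 11 (4S,5S)-5-[(1S)-1-acetoxypentadecyl]-4-(tert-butyldiphenylsilyloxy)-5-hydroxycyclopent-2-en-1-one
Conditions: Ac2O, pyridine, 4-(dimethylamino)pyridine (cat.), CH2Cl2, 0 °C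
Reagents that add atoms: acetic anhydride CC(=O)OC(C)=O
Why: 4-(Dimethylamino)pyridine-catalysed acetylation discriminates the secondary C1′ hydroxyl from the tertiary, hydrogen-bonded C5 hydroxyl, and the weakly basic medium avoids retro-aldol cleavage of the β-hydroxy ketone.

Step 8
Reactants: 11
Product: 12 (4S,5R)-5-[(1S)-1-acetoxypentadecyl]-4,5-dihydroxycyclopent-2-en-1-one (target)
Conditions: HF·pyridine, THF–pyridine, 0 °C → rt
Reagents that add atoms: none
Why: Fluoride-mediated silyl ether cleavage under buffered acidic conditions forms no alkoxide, so the acetate should stay on O1′ without acyl migration and the α-ketol and enone survive, giving the target with all three centres as set earlier.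

**Compound list**

1 | (R)-4-(tert-butyldimethylsilyloxy)cyclopent-2-en-1-one | O=C1C=C[C@H](O[Si](C)(C)C(C)(C)C)C1 | starting material
2 | pentadecanal | CCCCCCCCCCCCCCC=O | starting material
3 | lithium dienolate of 1 (C1–O–Li, C1=C5, C2=C3) | [Li]OC1=C[C@@H](O[Si](C)(C)C(C)(C)C)C=C1 | intermediate (not isolated)
4 | (4S,5R)-4-(tert-butyldimethylsilyloxy)-5-(1-hydroxypentadecyl)cyclopent-2-en-1-one, both C1′ epimers | CCCCCCCCCCCCCCC(O)[C@H]1C(=O)C=C[C@@H]1O[Si](C)(C)C(C)(C)C | intermediate
5 | C1′ methanesulfonate of 4 | CCCCCCCCCCCCCCC(OS(C)(=O)=O)[C@H]1C(=O)C=C[C@@H]1O[Si](C)(C)C(C)(C)C | intermediate (not isolated)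
6 | (4S,5E)-4-(tert-butyldimethylsilyloxy)-5-pentadecylidenecyclopent-2-en-1-one | CCCCCCCCCCCCCC/C=C1/C(=O)C=C[C@@H]1O[Si](C)(C)C(C)(C)C | intermediate
7 | (4S,5E)-4-hydroxy-5-pentadecylidenecyclopent-2-en-1-one | CCCCCCCCCCCCCC/C=C1/C(=O)C=C[C@@H]1O | intermediate
8 | TMEDA-chelated O5/O1′ osmate ester of the (4S,5S,1′S)-triol, 4-OH free | CCCCCCCCCCCCCC[C@@H]2O[Os-2]3(=O)(=O)([N+](C)(C)CC[N+]3(C)C)O[C@@]21C(=O)C=C[C@@H]1O | intermediate
9 | 4-O-tert-butyldiphenylsilyl ether of 8 | CCCCCCCCCCCCCC[C@@H]2O[Os-2]3(=O)(=O)([N+](C)(C)CC[N+]3(C)C)O[C@@]21C(=O)C=C[C@@H]1O[Si](c4ccccc4)(c4ccccc4)C(C)(C)C | intermediate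
10 | (4S,5S)-4-(tert-butyldiphenylsilyloxy)-5-hydroxy-5-[(1S)-1-hydroxypentadecyl]cyclopent-2-en-1-one | CCCCCCCCCCCCCC[C@H](O)[C@@]1(O)C(=O)C=C[C@@H]1O[Si](c2ccccc2)(c2ccccc2)C(C)(C)C | intermediate
11 | (4S,5S)-5-[(1S)-1-acetoxypentadecyl]-4-(tert-butyldiphenylsilyloxy)-5-hydroxycyclopent-2-en-1-one | CCCCCCCCCCCCCC[C@H](OC(C)=O)[C@@]1(O)C(=O)C=C[C@@H]1O[Si](c2ccccc2)(c2ccccc2)C(C)(C)C | intermediate
12 | (4S,5R)-5-[(1S)-1-acetoxypentadecyl]-4,5-dihydroxycyclopent-2-en-1-one | CCCCCCCCCCCCCC[C@H](OC(C)=O)[C@@]1(O)C(=O)C=C[C@@H]1O | target

**Totals**

Total step count: 8. Longest linear sequence: 8 steps (1 → 12).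

**Steps most likely to fail**

Step 4. The oxidant may add to the ring alkene C2=C3, which is also allylic to 4-OH, or to both alkenes, so that site selectivity is lost. The fallback masks the ring enone and sets out from 7. Thiophenol with catalytic Et3N in CH2Cl2 at 0 °C should add to C3 by thia-Michael addition, since soft nucleophiles attack the endocyclic enone of such cross-conjugated dienones, anti to 4-OH. This gives (3R,4R,5E)-4-hydroxy-5-pentadecylidene-3-(phenylsulfanyl)cyclopentan-1-one F1. OsO4·TMEDA in CH2Cl2 at −78 °C then finds only the exocyclic alkene and, guided by 4-OH and with the top face shielded by the sulfide, should give the O5/O1′ osmate ester of the 3-phenylsulfanyl ketone F2. Oxidation with 3-chloroperbenzoic acid at −78 °C gives the sulfoxide of F2 F3. Warming with Et3N eliminates benzenesulfenic acid, restores C2=C3 and rejoins the route at 8.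

Step 6. The acidic methanolysis that frees the diol from osmium may also strip or shift the silyl ether on O4, which would erase the distinction between O4 and O1′. The fallback removes osmium before any silyl group is present and sets out from 8. Methanolic HCl should release the free triol (4S,5S)-4,5-dihydroxy-5-[(1S)-1-hydroxypentadecyl]cyclopent-2-en-1-one F4. The hydroxyls are then told apart by size alone. TBDPSCl and imidazole in DMF at 0 °C should silylate the ring allylic 4-OH ahead of the side-chain carbinol, which is flanked by the quaternary C5 and the chain, and ahead of the tertiary 5-OH. This comes back to the route at 10.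

Step 1. β-Elimination of silanolate from the C5 enolate, leading to a cyclopentadienone that dimerises, or proton transfer to the aldolate, may outpace C–C bond formation. The fallback builds the ring substituents by oxidation of a fulvene and sets out from 2 and freshly cracked cyclopentadiene. Pyrrolidine in MeOH should condense them to 6-tetradecylfulvene F5. Tetraphenylporphyrin-sensitised photooxygenation in CH2Cl2 at −78 °C gives the (4+2) endoperoxide 7-pentadecylidene-2,3-dioxabicyclo[2.2.1]hept-5-ene F6. Et3N opens it in the same flask by Kornblum–DeLaMare rearrangement, preferentially through the bridgehead hydrogen remote from the chain, to racemic (E)-4-hydroxy-5-pentadecylidenecyclopent-2-en-1-one F7. Kinetic resolution with lipase from Burkholderia cepacia and vinyl acetate is expected, from the size rule for lipase acylation of secondary alcohols, to acetylate the 4R alcohol and leave the 4S alcohol. This is 7, so steps 1–3 are bypassed.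

**Further compounds**

F1 | step 4 | (3R,4R,5E)-4-hydroxy-5-pentadecylidene-3-(phenylsulfanyl)cyclopentan-1-one | CCCCCCCCCCCCCC/C=C1/C(=O)C[C@@H](Sc2ccccc2)[C@@H]1O
F2 | step 4 | TMEDA-chelated O5/O1′ osmate ester of the 3-phenylsulfanyl ketone | CCCCCCCCCCCCCC[C@@H]2O[Os-2]3(=O)(=O)([N+](C)(C)CC[N+]3(C)C)O[C@@]21C(=O)C[C@@H](Sc4ccccc4)[C@@H]1O
F3 | step 4 | sulfoxide of F2 (configuration at sulfur not defined) | CCCCCCCCCCCCCC[C@@H]2O[Os-2]3(=O)(=O)([N+](C)(C)CC[N+]3(C)C)O[C@@]21C(=O)C[C@@H](S(=O)c4ccccc4)[C@@H]1O
F4 | step 6 | (4S,5S)-4,5-dihydroxy-5-[(1S)-1-hydroxypentadecyl]cyclopent-2-en-1-one | CCCCCCCCCCCCCC[C@H](O)[C@@]1(O)C(=O)C=C[C@@H]1O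
F5 | step 1 | 6-tetradecylfulvene | CCCCCCCCCCCCCCC=C1C=CC=C1
F6 | step 1 | 7-pentadecylidene-2,3-dioxabicyclo[2.2.1]hept-5-ene (racemic) | CCCCCCCCCCCCCCC=C1C2C=CC1OO2
F7 | step 1 | racemic (E)-4-hydroxy-5-pentadecylidenecyclopent-2-en-1-one | CCCCCCCCCCCCCC/C=C1/C(=O)C=CC1O
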